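Everything rests on disconnecting the O–C15 bond of the oxane ring. Its oxygen bridges two fully substituted carbons, C11 and the gem-dimethyl carbon C15, next to the C14 ester carbinol; such an ether cannot be made by substitution at either carbon, but it is the Markovnikov adduct of the C11 hydroxyl and a C14 isopropenyl group. One cobalt-hydride hydrogen atom transfer with radical-polar crossover forms this bond and closes the oxane on the finished 15-membered macrolactone under neutral conditions. The precursor is that macrolactone with ring A, both secondary bromides, the free C10/C11 bromohydrin, the C14 isopropenyl group and the phenol kept as a silyl ether.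

Key step: step 19

Remark: atoms carry the numbers of the natural product (C1 benzylic CH2; C2=C3, C6 and C7 in ring A; C10 CHBr; C11 and C15 ether carbons; C14 ester carbinol). For step 10 it is assumed that one member of the quinine/quinidine-derived catalyst pair delivers the 10R,11R lactone; a trial run settles which, since the two outcomes are diastereomers.

Step 1
Reactants: 1 2-(2-bromoethyl)-1,3-dioxolane; 2 propyne; 3 oxirane
Product: 6 (3Z)-6-(1,3-dioxolan-2-yl)-4-methylhex-3-en-1-ol, via Grignard reagent 4 (not isolated), via alkenylcopper 5 (not isolated)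
Conditions: Mg, THF, 25 °C; CuBr·SMe2, Et2O/Me2S, −45 °C; propyne, −25 °C; 1-pentynyllithium (from 1-pentyne, n-BuLi), HMPA, then oxirane, −40 → −15 °C; aq. NH4Cl
Reagents that add atoms: none
Why: Normant carbocupration: the alkylcopper adds syn across propyne with the new C11–C12 bond at the internal carbon, and the alkenyl–copper bond (as the mixed pentynyl cuprate) then opens oxirane with retention, so C9 and C12 end up cis and the (Z)-C10=C11 geometry is fixed.

Step 2
Reactants: 6 (3Z)-6-(1,3-dioxolan-2-yl)-4-methylhex-3-en-1-ol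
Product: 7 2-[(3Z)-6-iodo-3-methylhex-3-en-1-yl]-1,3-dioxolane
Conditions: I2, PPh3, imidazole, CH2Cl2, 0 °C → rt
Reagents that add atoms: iodine, II
Why: Appel-type iodination of a primary alcohol proceeds by SN2 at C8 under buffered conditions that spare the acetal and the trisubstituted alkene.

Step 3
Reactants: 8 2-methylcyclohexane-1,3-dione
Product: 9 3-(2,2-dimethylhydrazinyl)-2-methylcyclohex-2-en-1-one
Conditions: Me2NNH2, TsOH (cat.), toluene, 80 °C
Reagents that add atoms: N,N-dimethylhydrazine, CN(C)N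
Why: Condensation of one carbonyl gives the vinylogous hydrazide, whose anion is alkylated on carbon by unactivated halides where the dione enolate itself would react on oxygen.

Step 4
Reactants: 9 3-(2,2-dimethylhydrazinyl)-2-methylcyclohex-2-en-1-one; 7 2-[(3Z)-6-iodo-3-methylhex-3-en-1-yl]-1,3-dioxolane
Product: 11 2-[(3Z)-6-(1,3-dioxolan-2-yl)-4-methylhex-3-en-1-yl]-2-methylcyclohexane-1,3-dione, via alkylated hydrazone 10 (not isolated)
Conditions: KH, THF, 0 °C; 7, 0 °C → rt; then Cu(OAc)2·H2O, THF/H2O, rt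
Reagents that add atoms: water, O
Why: Aza-enolate (hydrazone) alkylation with the primary iodide forms the C7–C8 bond and the quaternary carbon, and cupric-acetate-assisted hydrolysis, mild enough for the dioxolane, returns the symmetric achiral 1,3-dione.

Step 5
Reactants: 11 2-[(3Z)-6-(1,3-dioxolan-2-yl)-4-methylhex-3-en-1-yl]-2-methylcyclohexane-1,3-dione
Product: 12 (2R,3R)-2-[(3Z)-6-(1,3-dioxolan-2-yl)-4-methylhex-3-en-1-yl]-3-hydroxy-2-methylcyclohexan-1-one
Conditions: (S)-Me-CBS (0.3 equiv), catecholborane (1.1 equiv), toluene, −60 °C; MeOH, pH 7 buffer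
Reagents that add atoms: none
Why: Corey–Bakshi–Shibata reduction desymmetrizes the dione: the (S)-oxazaborolidine treats the quaternary carbon as the large group and should give the R carbinol (future C6), while hydride enters on the methyl side so that the hydroxyl is cis to the long chain, which fixes C7 as well.

Step 6
Reactants: 12 (2R,3R)-2-[(3Z)-6-(1,3-dioxolan-2-yl)-4-methylhex-3-en-1-yl]-3-hydroxy-2-methylcyclohexan-1-one
Product: 13 (2S,3S)-3-bromo-2-[(3Z)-6-(1,3-dioxolan-2-yl)-4-methylhex-3-en-1-yl]-2-methylcyclohexan-1-one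
Conditions: PPh3, CBr4, NaHCO3, CH2Cl2, 0 → 40 °C
Reagents that add atoms: carbon tetrabromide, BrC(Br)(Br)Br
Why: Appel bromination: bromide displaces the oxyphosphonium with inversion to place the C6 bromide cis to the C7 methyl, the flanking ketone disfavouring ionization and the quaternary α-carbon excluding elimination through an enolate.

Step 7
Reactants: 13 (2S,3S)-3-bromo-2-[(3Z)-6-(1,3-dioxolan-2-yl)-4-methylhex-3-en-1-yl]-2-methylcyclohexan-1-one
Product: 14 (2S,3S)-3-bromo-2-[(3Z)-6-(1,3-dioxolan-2-yl)-4-methylhex-3-en-1-yl]-2,6-dimethylcyclohexan-1-one (C6 epimers)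
Conditions: LDA, THF, −78 °C; MeI, −78 → −30 °C
Reagents that add atoms: iodomethane, CI
Why: Kinetic enolate alkylation: the only enolizable position is the CH2 remote from the quaternary carbon, so the future C3 methyl is installed there (its configuration is irrelevant because the carbon becomes sp2 in step 8), and α-deprotonation at −78 °C is faster than attack of the base on the hindered bromide.

Step 8
Reactants: 14 (2S,3S)-3-bromo-2-[(3Z)-6-(1,3-dioxolan-2-yl)-4-methylhex-3-en-1-yl]-2,6-dimethylcyclohexan-1-one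
Product: 15 (5S,6S)-5-bromo-6-[(3Z)-6-(1,3-dioxolan-2-yl)-4-methylhex-3-en-1-yl]-2,6-dimethylcyclohex-1-en-1-yl trifluoromethanesulfonate
Conditions: KHMDS, THF, −78 → −40 °C; PhNTf2, −78 → 0 °C
Reagents that add atoms: N-phenylbis(trifluoromethanesulfonimide), FC(F)(F)S(=O)(=O)N(c1ccccc1)S(=O)(=O)C(F)(F)F
Why: Enolate O-triflation: the single remaining α-hydrogen is removed and the tetrasubstituted enolate is trapped on oxygen, giving the C2=C3 enol triflate with no regiochemical choice.

Step 9
Reactants: 15 (5S,6S)-5-bromo-6-[(3Z)-6-(1,3-dioxolan-2-yl)-4-methylhex-3-en-1-yl]-2,6-dimethylcyclohex-1-en-1-yl trifluoromethanesulfonate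
Product: 17 (4Z)-7-[(1S,6S)-6-bromo-1,3-dimethyl-2-(trifluoromethanesulfonyloxy)cyclohex-2-en-1-yl]-4-methylhept-4-enoic acid, via aldehyde 16 (not isolated)
Conditions: (a) 2 M HCl, THF, rt; (b) NaClO2, NaH2PO4, 2-methyl-2-butene, t-BuOH/H2O, 0 °C
Reagents that add atoms: water, O; sodium chlorite, [Na+].[O-]Cl=O
Why: Acetal hydrolysis followed by Pinnick oxidation unmasks the C14 acid, the electron-poor enol triflate and the alkyl bromide being inert and 2-methyl-2-butene protecting the C10=C11 alkene from hypochlorous acid.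

Step 10
Reactants: 17 (4Z)-7-[(1S,6S)-6-bromo-1,3-dimethyl-2-(trifluoromethanesulfonyloxy)cyclohex-2-en-1-yl]-4-methylhept-4-enoic acid
Product: 18 (5S,6S)-5-bromo-6-{(3R)-3-bromo-3-[(2R)-2-methyl-5-oxooxolan-2-yl]propyl}-2,6-dimethylcyclohex-1-en-1-yl trifluoromethanesulfonate
Conditions: cinchona amino-thiocarbamate catalyst (10 mol%), NBS, CHCl3/toluene, −78 °C
Reagents that add atoms: N-bromosuccinimide, BrN1C(=O)CCC1=O
Why: Catalytic enantioselective bromolactonization (5-exo, anti addition): the carboxylate opens the catalyst-bound bromonium ion at the more substituted C11 while bromine stays on C10, so the Z geometry fixes the relative configuration, the catalyst antipode fixes the face (10R,11R), and the enol triflate is too electron-poor to compete for bromine.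

Step 11
Reactants: 19 4-hydroxy-3-methylbenzoic acid
Product: 20 tert-butyl 4-hydroxy-3-methylbenzoate
Conditions: t-BuOC(=NH)CCl3, CH2Cl2/cyclohexane, rt
Reagents that add atoms: tert-butyl 2,2,2-trichloroacetimidate, CC(C)(C)OC(=N)C(Cl)(Cl)Cl
Why: Imidate esterification is promoted by the carboxylic acid itself and leaves the less acidic phenol alone, giving an ester bulky enough to survive the organolithium of step 15.

Step 12
Reactants: 20 tert-butyl 4-hydroxy-3-methylbenzoate
Product: 21 tert-butyl 3-methyl-4-{[tri(propan-2-yl)silyl]oxy}benzoate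
Conditions: TIPSCl, imidazole, DMF, rt
Reagents that add atoms: chlorotri(propan-2-yl)silane, CC(C)[Si](Cl)(C(C)C)C(C)C
Why: Standard phenol silylation gives an aryl silyl ether that tolerates radical bromination, organozinc, organolithium and acylation conditions.

Step 13
Reactants: 21 tert-butyl 3-methyl-4-{[tri(propan-2-yl)silyl]oxy}benzoate
Product: 22 tert-butyl 3-(bromomethyl)-4-{[tri(propan-2-yl)silyl]oxy}benzoate
Conditions: NBS, AIBN (cat.), PhCF3, 85 °C
Reagents that add atoms: N-bromosuccinimide, BrN1C(=O)CCC1=O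
Why: Wohl–Ziegler bromination: the benzylic methyl group is the only activated C–H position and the ester-deactivated ring resists electrophilic bromination.

Step 14
Reactants: 22 tert-butyl 3-(bromomethyl)-4-{[tri(propan-2-yl)silyl]oxy}benzoate; 18 (5S,6S)-5-bromo-6-{(3R)-3-bromo-3-[(2R)-2-methyl-5-oxooxolan-2-yl]propyl}-2,6-dimethylcyclohex-1-en-1-yl trifluoromethanesulfonate
Product: 24 tert-butyl 3-{[(5S,6S)-5-bromo-6-{(3R)-3-bromo-3-[(2R)-2-methyl-5-oxooxolan-2-yl]propyl}-2,6-dimethylcyclohex-1-en-1-yl]methyl}-4-{[tri(propan-2-yl)silyl]oxy}benzoate, via benzylzinc bromide 23 (not isolated)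
Conditions: Zn dust, LiCl, THF, 0 → 25 °C (solution decanted from excess Zn); then 18, Pd(PPh3)4 (zerovalent palladium, 5 mol%), THF, 50 °C
Reagents that add atoms: none
Why: Negishi coupling: zinc inserts only into the benzylic C–Br bond and the palladium catalyst joins the benzylzinc to the enol triflate under neutral conditions to form C1–C2, while the secondary alkyl bromides and the lactone react with neither Pd(PPh3)4 nor the organozinc.

Step 15
Reactants: 24 tert-butyl 3-{[(5S,6S)-5-bromo-6-{(3R)-3-bromo-3-[(2R)-2-methyl-5-oxooxolan-2-yl]propyl}-2,6-dimethylcyclohex-1-en-1-yl]methyl}-4-{[tri(propan-2-yl)silyl]oxy}benzoate; 25 2-bromopropene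
Product: 27 tert-butyl 3-{[(5S,6S)-5-bromo-6-[(3R,4R)-3-bromo-4-hydroxy-4,8-dimethyl-7-oxonon-8-en-1-yl]-2,6-dimethylcyclohex-1-en-1-yl]methyl}-4-{[tri(propan-2-yl)silyl]oxy}benzoate, via 2-propenyllithium 26 (not isolated)
Conditions: 25, t-BuLi (2 equiv), Et2O, −78 °C; then 24, THF, −78 °C; AcOH, −78 °C
Reagents that add atoms: none
Why: Mono-addition of an alkenyllithium to a γ-lactone: at −78 °C the lithium hemiketal persists until the acidic quench, so the enone is released only after the reagent is gone, the tert-butyl benzoate is too hindered to compete, and no C11 alkoxide is present that could close an epoxide.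

Step 16
Reactants: 27 tert-butyl 3-{[(5S,6S)-5-bromo-6-[(3R,4R)-3-bromo-4-hydroxy-4,8-dimethyl-7-oxonon-8-en-1-yl]-2,6-dimethylcyclohex-1-en-1-yl]methyl}-4-{[tri(propan-2-yl)silyl]oxy}benzoate
Product: 28 tert-butyl 3-{[(5S,6S)-5-bromo-6-[(3R,4R,7S)-3-bromo-4,7-dihydroxy-4,8-dimethylnon-8-en-1-yl]-2,6-dimethylcyclohex-1-en-1-yl]methyl}-4-{[tri(propan-2-yl)silyl]oxy}benzoate
Conditions: (R)-Me-CBS (0.5 equiv), catecholborane (3 equiv), toluene/CH2Cl2, −78 °C; MeOH, pH 7 buffer
Reagents that add atoms: none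
Why: Corey–Bakshi–Shibata 1,2-reduction of the enone: the isopropenyl group acts as the large substituent so the (R)-oxazaborolidine should give the 14S allylic alcohol, and the tertiary hydroxyl is first capped as its catechol borate, which keeps the ketone in the open form.

Step 17
Reactants: 28 tert-butyl 3-{[(5S,6S)-5-bromo-6-[(3R,4R,7S)-3-bromo-4,7-dihydroxy-4,8-dimethylnon-8-en-1-yl]-2,6-dimethylcyclohex-1-en-1-yl]methyl}-4-{[tri(propan-2-yl)silyl]oxy}benzoate
Product: 30 3-{[(5S,6S)-5-bromo-6-[(3R,4R,7S)-3-bromo-4,7-dihydroxy-4,8-dimethylnon-8-en-1-yl]-2,6-dimethylcyclohex-1-en-1-yl]methyl}-4-{[tri(propan-2-yl)silyl]oxy}benzoic acid, via tris(trimethylsilyl) intermediate 29 (not isolated)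
Conditions: TMSOTf, 2,6-lutidine, CH2Cl2, 0 °C; then citric acid, MeOH/H2O, 0 °C → rt
Reagents that add atoms: none
Why: Silyl-triflate cleavage of the tert-butyl ester gives the silyl ester without protic acid or base, and mild acidic methanolysis then strips all trimethylsilyl groups, so the bromohydrin never meets base (epoxide formation) and the allylic alcohol never meets strong acid.

Step 18
Reactants: 30 3-{[(5S,6S)-5-bromo-6-[(3R,4R,7S)-3-bromo-4,7-dihydroxy-4,8-dimethylnon-8-en-1-yl]-2,6-dimethylcyclohex-1-en-1-yl]methyl}-4-{[tri(propan-2-yl)silyl]oxy}benzoic acid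
Product: 31 TIPS-protected isopropenyl bromohydrin macrolactone (15-membered; 6S,7S,10R,11R,14S)
Conditions: MNBA, DMAP, CH2Cl2 (1 mM, slow addition), rt
Reagents that add atoms: none
Why: Shiina macrolactonization: the mixed anhydride acylates the secondary C14 hydroxyl with retention, the tertiary C11 hydroxyl being too hindered, high dilution favours the 15-membered ring, and DMAP at room temperature is not basic enough to close the bromohydrin.

Step 19
Reactants: 31 TIPS-protected isopropenyl bromohydrin macrolactone (15-membered; 6S,7S,10R,11R,14S)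
Product: 32 O-triisopropylsilyl ether of the target
Conditions: Co(salen) (C16H14CoN2O2, divalent cobalt, 10 mol%), N-fluoro-2,4,6-trimethylpyridinium tetrafluoroborate, PhSiH3, PhCF3, 0 °C → rt, argon
Reagents that add atoms: none
Why: The N-fluoropyridinium salt oxidizes Co(salen) and PhSiH3 converts the resulting cobalt fluoride into a trivalent cobalt hydride, which passes a hydrogen atom to the CH2 terminus of the isopropenyl group; the tertiary C15 radical is caught by cobalt and oxidized once more to a tetravalent alkylcobalt, a C15 cation equivalent that the C11 hydroxyl displaces with loss of a proton to the collidine. The closest known reaction type is the cobalt-salen Mukaiyama-type Markovnikov hydroalkoxylation of unactivated alkenes, which accepts tertiary alcohols and 1,1-disubstituted alkenes. The oxane ring closes in the 6-exo-trig mode through a chair-like transition state. No stereocentre is formed, because C15 carries two methyl groups and C11 and C14 keep their configurations. The step needs chemoselectivity for the isopropenyl group over the C2=C3 alkene, secured by the shielding of that tetrasubstituted alkene between C7 and the benzyl group, and capture of C15 by the C11 oxygen, secured by the six-membered ring; attack by the neighbouring benzoate carbonyl should be reversible, and the resulting dioxolanylium ion can still be opened at C15 by the same hydroxyl. The neutral, non-nucleophilic medium should leave both secondary bromides, the bromohydrin, the macrolactone and the aryl silyl ether untouched.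

Step 20
Reactants: 32 O-triisopropylsilyl ether of the target
Product: 33 target
Conditions: TBAF, AcOH, THF, 0 °C
Reagents that add atoms: none
Why: Buffered fluoride desilylation of the aryl silyl ether; the C11 oxygen is now an ether, so no epoxide can form, and the lactone and the secondary bromides are stable at 0 °C.

Compound list
1 | 2-(2-bromoethyl)-1,3-dioxolane | BrCCC1OCCO1 | starting material
2 | propyne | CC#C | starting material
3 | oxirane | C1CO1 | starting material
4 | [2-(1,3-dioxolan-2-yl)ethyl]magnesium bromide | Br[Mg]CCC1OCCO1 | intermediate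
5 | [(1Z)-4-(1,3-dioxolan-2-yl)-2-methylbut-1-en-1-yl]copper (MgBr2·SMe2 complex) | O1CCOC1CC/C(C)=C\[Cu] | intermediate
6 | (3Z)-6-(1,3-dioxolan-2-yl)-4-methylhex-3-en-1-ol | O1CCOC1CC/C(C)=C\CCO | intermediate
7 | 2-[(3Z)-6-iodo-3-methylhex-3-en-1-yl]-1,3-dioxolane | O1CCOC1CC/C(C)=C\CCI | intermediate
8 | 2-methylcyclohexane-1,3-dione | CC1C(=O)CCCC1=O | starting material
9 | 3-(2,2-dimethylhydrazinyl)-2-methylcyclohex-2-en-1-one | CN(C)NC1=C(C)C(=O)CCC1 | intermediate
10 | 3-(dimethylhydrazinylidene)-2-[(3Z)-6-(1,3-dioxolan-2-yl)-4-methylhex-3-en-1-yl]-2-methylcyclohexan-1-one (racemic) | O1CCOC1CC/C(C)=C\CCC2(C)C(=O)CCCC2=NN(C)C | intermediate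
11 | 2-[(3Z)-6-(1,3-dioxolan-2-yl)-4-methylhex-3-en-1-yl]-2-methylcyclohexane-1,3-dione | O1CCOC1CC/C(C)=C\CCC2(C)C(=O)CCCC2=O | intermediate
12 | (2R,3R)-2-[(3Z)-6-(1,3-dioxolan-2-yl)-4-methylhex-3-en-1-yl]-3-hydroxy-2-methylcyclohexan-1-one | O1CCOC1CC/C(C)=C\CC[C@]2(C)[C@H](O)CCCC2=O | intermediate
13 | (2S,3S)-3-bromo-2-[(3Z)-6-(1,3-dioxolan-2-yl)-4-methylhex-3-en-1-yl]-2-methylcyclohexan-1-one | O1CCOC1CC/C(C)=C\CC[C@]2(C)[C@@H](Br)CCCC2=O | intermediate
14 | (2S,3S)-3-bromo-2-[(3Z)-6-(1,3-dioxolan-2-yl)-4-methylhex-3-en-1-yl]-2,6-dimethylcyclohexan-1-one (C6 epimers) | O1CCOC1CC/C(C)=C\CC[C@]2(C)[C@@H](Br)CCC(C)C2=O | intermediate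
15 | (5S,6S)-5-bromo-6-[(3Z)-6-(1,3-dioxolan-2-yl)-4-methylhex-3-en-1-yl]-2,6-dimethylcyclohex-1-en-1-yl trifluoromethanesulfonate | O1CCOC1CC/C(C)=C\CC[C@]2(C)[C@@H](Br)CCC(C)=C2OS(=O)(=O)C(F)(F)F | intermediate
16 | (5S,6S)-5-bromo-2,6-dimethyl-6-[(3Z)-4-methyl-7-oxohept-3-en-1-yl]cyclohex-1-en-1-yl trifluoromethanesulfonate | O=CCC/C(C)=C\CC[C@]1(C)[C@@H](Br)CCC(C)=C1OS(=O)(=O)C(F)(F)F | intermediate
17 | (4Z)-7-[(1S,6S)-6-bromo-1,3-dimethyl-2-(trifluoromethanesulfonyloxy)cyclohex-2-en-1-yl]-4-methylhept-4-enoic acid | OC(=O)CC/C(C)=C\CC[C@]1(C)[C@@H](Br)CCC(C)=C1OS(=O)(=O)C(F)(F)F | intermediate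
18 | (5S,6S)-5-bromo-6-{(3R)-3-bromo-3-[(2R)-2-methyl-5-oxooxolan-2-yl]propyl}-2,6-dimethylcyclohex-1-en-1-yl trifluoromethanesulfonate | O=C1CC[C@@](C)(O1)[C@H](Br)CC[C@]2(C)[C@@H](Br)CCC(C)=C2OS(=O)(=O)C(F)(F)F | intermediate
19 | 4-hydroxy-3-methylbenzoic acid | Cc1cc(ccc1O)C(O)=O | starting material
20 | tert-butyl 4-hydroxy-3-methylbenzoate | Cc1cc(ccc1O)C(=O)OC(C)(C)C | intermediate
21 | tert-butyl 3-methyl-4-{[tri(propan-2-yl)silyl]oxy}benzoate | Cc1cc(ccc1O[Si](C(C)C)(C(C)C)C(C)C)C(=O)OC(C)(C)C | intermediate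
22 | tert-butyl 3-(bromomethyl)-4-{[tri(propan-2-yl)silyl]oxy}benzoate | BrCc1cc(ccc1O[Si](C(C)C)(C(C)C)C(C)C)C(=O)OC(C)(C)C | intermediate
23 | {5-(tert-butoxycarbonyl)-2-[tri(propan-2-yl)silyloxy]benzyl}zinc bromide | Br[Zn]Cc1cc(ccc1O[Si](C(C)C)(C(C)C)C(C)C)C(=O)OC(C)(C)C | intermediate
24 | tert-butyl 3-{[(5S,6S)-5-bromo-6-{(3R)-3-bromo-3-[(2R)-2-methyl-5-oxooxolan-2-yl]propyl}-2,6-dimethylcyclohex-1-en-1-yl]methyl}-4-{[tri(propan-2-yl)silyl]oxy}benzoate | O=C1CC[C@@](C)(O1)[C@H](Br)CC[C@]2(C)[C@@H](Br)CCC(C)=C2Cc3cc(ccc3O[Si](C(C)C)(C(C)C)C(C)C)C(=O)OC(C)(C)C | intermediate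
25 | 2-bromopropene | CC(Br)=C | starting material
26 | prop-1-en-2-yllithium | [Li]C(C)=C | intermediate
27 | tert-butyl 3-{[(5S,6S)-5-bromo-6-[(3R,4R)-3-bromo-4-hydroxy-4,8-dimethyl-7-oxonon-8-en-1-yl]-2,6-dimethylcyclohex-1-en-1-yl]methyl}-4-{[tri(propan-2-yl)silyl]oxy}benzoate | C=C(C)C(=O)CC[C@@](C)(O)[C@H](Br)CC[C@]1(C)[C@@H](Br)CCC(C)=C1Cc2cc(ccc2O[Si](C(C)C)(C(C)C)C(C)C)C(=O)OC(C)(C)C | intermediate
28 | tert-butyl 3-{[(5S,6S)-5-bromo-6-[(3R,4R,7S)-3-bromo-4,7-dihydroxy-4,8-dimethylnon-8-en-1-yl]-2,6-dimethylcyclohex-1-en-1-yl]methyl}-4-{[tri(propan-2-yl)silyl]oxy}benzoate | C=C(C)[C@@H](O)CC[C@@](C)(O)[C@H](Br)CC[C@]1(C)[C@@H](Br)CCC(C)=C1Cc2cc(ccc2O[Si](C(C)C)(C(C)C)C(C)C)C(=O)OC(C)(C)C | intermediate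
29 | trimethylsilyl 3-{[(5S,6S)-5-bromo-6-[(3R,4R,7S)-3-bromo-4,8-dimethyl-4,7-bis(trimethylsilyloxy)non-8-en-1-yl]-2,6-dimethylcyclohex-1-en-1-yl]methyl}-4-{[tri(propan-2-yl)silyl]oxy}benzoate | C=C(C)[C@@H](O[Si](C)(C)C)CC[C@@](C)(O[Si](C)(C)C)[C@H](Br)CC[C@]1(C)[C@@H](Br)CCC(C)=C1Cc2cc(ccc2O[Si](C(C)C)(C(C)C)C(C)C)C(=O)O[Si](C)(C)C | intermediate
30 | 3-{[(5S,6S)-5-bromo-6-[(3R,4R,7S)-3-bromo-4,7-dihydroxy-4,8-dimethylnon-8-en-1-yl]-2,6-dimethylcyclohex-1-en-1-yl]methyl}-4-{[tri(propan-2-yl)silyl]oxy}benzoic acid | C=C(C)[C@@H](O)CC[C@@](C)(O)[C@H](Br)CC[C@]1(C)[C@@H](Br)CCC(C)=C1Cc2cc(ccc2O[Si](C(C)C)(C(C)C)C(C)C)C(O)=O | intermediate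
31 | 15-membered macrolactone (benzoate of the C14 alcohol, arene joined to C2 through C1H2, C2=C3 in ring A) with (6S)-Br, (7S)-methyl, (10R)-Br, (11R)-hydroxy/methyl and (14S)-prop-1-en-2-yl; phenol as triisopropylsilyl ether | CC1=C2Cc3cc(ccc3O[Si](C(C)C)(C(C)C)C(C)C)C(=O)O[C@H](C(C)=C)CC[C@@](C)(O)[C@H](Br)CC[C@]2(C)[C@@H](Br)CC1 | intermediate
32 | O-triisopropylsilyl ether of the target | CC1=C2Cc3cc(ccc3O[Si](C(C)C)(C(C)C)C(C)C)C(=O)O[C@H]3CC[C@@](C)(OC3(C)C)[C@H](Br)CC[C@]2(C)[C@@H](Br)CC1 | intermediate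
33 | target | CC1=C2Cc3cc(ccc3O)C(=O)O[C@H]3CC[C@@](C)(OC3(C)C)[C@H](Br)CC[C@]2(C)[C@@H](Br)CC1 | target

Total step count: 20. Longest linear sequence: 16 steps (steps 1, 2, 4–10 and 14–20, counted from 1).

Steps most likely to fail

Step 6. Backside attack of bromide on the oxyphosphonium at a carbinol flanked by the quaternary C7 may be outpaced by elimination toward C5, or the activated alcohol may simply not react. The fallback sets out from 12 and returns at 13, and it separates activation from displacement. Tf2O and pyridine in CH2Cl2 at −30 °C should convert 12 into (1R,2R)-2-[(3Z)-6-(1,3-dioxolan-2-yl)-4-methylhex-3-en-1-yl]-2-methyl-3-oxocyclohexyl trifluoromethanesulfonate F1. This sulfonate is then displaced with inversion by Bu4NBr in toluene at 0–25 °C to give 13. A discrete and much better leaving group replaces the crowded phosphonium intermediate, and the adjacent ketone still disfavours ionization and skeletal rearrangement.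

Step 10. The catalyst may discriminate poorly between the faces of a purely alkyl-substituted alkene that lies far from the ring A stereocentres, so that the 10S,11S lactone forms alongside. The fallback sets out from 17 and returns at 18; it installs oxygen first by reagent-controlled epoxidation and brings in bromine afterwards by ring opening. Esterification of 17 (TMSCHN2, toluene/MeOH) should give methyl (4Z)-7-[(1S,6S)-6-bromo-1,3-dimethyl-2-(trifluoromethanesulfonyloxy)cyclohex-2-en-1-yl]-4-methylhept-4-enoate F2. Shi epoxidation (the fructose-derived ketone enantiomer that gives the 10S,11R epoxide, Oxone, K2CO3, MeCN/dimethoxymethane/H2O, 0 °C) should give methyl 3-[(2R,3S)-3-{2-[(1S,6S)-6-bromo-1,3-dimethyl-2-(trifluoromethanesulfonyloxy)cyclohex-2-en-1-yl]ethyl}-2-methyloxiran-2-yl]propanoate F3. Li2NiBr4 in THF opens the epoxide at the secondary C10 with inversion to methyl (4R,5R)-5-bromo-7-[(1S,6S)-6-bromo-1,3-dimethyl-2-(trifluoromethanesulfonyloxy)cyclohex-2-en-1-yl]-4-hydroxy-4-methylheptanoate F4, and catalytic TsOH in toluene closes the lactone to 18, with the same anti relationship of bromine and oxygen.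

Step 19. The C15 cation equivalent may be intercepted irreversibly by the neighbouring benzoate carbonyl, which would lead to acyl migration or hydration on work-up, or the isopropenyl group may be reduced by a second hydrogen atom transfer before cobalt captures the radical. The fallback sets out from 31 and returns at 32, and it is a polar two-stage Markovnikov cyclization. Intramolecular oxymercuration with Hg(OAc)2 in THF at 0 °C, followed by aqueous NaCl, should give the 15-(chloromercuriomethyl) analogue of 32 (chloromercurio group on one C15 methyl, both C15 epimers) F5. Reductive demercuration with NaBH4 in THF/H2O at 0 °C then replaces mercury by hydrogen, which removes the C15 stereocentre and gives 32.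

Further compounds
F1 | step 6 | (1R,2R)-2-[(3Z)-6-(1,3-dioxolan-2-yl)-4-methylhex-3-en-1-yl]-2-methyl-3-oxocyclohexyl trifluoromethanesulfonate | O1CCOC1CC/C(C)=C\CC[C@]2(C)[C@H](OS(=O)(=O)C(F)(F)F)CCCC2=O
F2 | step 10 | methyl (4Z)-7-[(1S,6S)-6-bromo-1,3-dimethyl-2-(trifluoromethanesulfonyloxy)cyclohex-2-en-1-yl]-4-methylhept-4-enoate | COC(=O)CC/C(C)=C\CC[C@]1(C)[C@@H](Br)CCC(C)=C1OS(=O)(=O)C(F)(F)F
F3 | step 10 | methyl 3-[(2R,3S)-3-{2-[(1S,6S)-6-bromo-1,3-dimethyl-2-(trifluoromethanesulfonyloxy)cyclohex-2-en-1-yl]ethyl}-2-methyloxiran-2-yl]propanoate | COC(=O)CC[C@@]1(C)O[C@H]1CC[C@]2(C)[C@@H](Br)CCC(C)=C2OS(=O)(=O)C(F)(F)F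
F4 | step 10 | methyl (4R,5R)-5-bromo-7-[(1S,6S)-6-bromo-1,3-dimethyl-2-(trifluoromethanesulfonyloxy)cyclohex-2-en-1-yl]-4-hydroxy-4-methylheptanoate | COC(=O)CC[C@@](C)(O)[C@H](Br)CC[C@]1(C)[C@@H](Br)CCC(C)=C1OS(=O)(=O)C(F)(F)F
F5 | step 19 | 15-(chloromercuriomethyl) analogue of 32 (chloromercurio group on one C15 methyl, C15 epimers) | CC1=C2Cc3cc(ccc3O[Si](C(C)C)(C(C)C)C(C)C)C(=O)O[C@H]3CC[C@@](C)(OC3(C)C[Hg]Cl)[C@H](Br)CC[C@]2(C)[C@@H](Br)CC1
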